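**Assumption:** the SMILES decodes as the (2R,3R)-trans-2,3-dihydro-1,4-benzodioxine (7′R,8′R) with an E-stilbene, and that isomer is made. The facial sense of the (S,S)-Ru catalyst in Step 5 is predicted from the standard aryl-ketone model. If HPLC or Mosher analysis of 8 shows the opposite sense, the (R,R)-catalyst is used instead.

## Retrosynthetic overview
1. The target comes from one global hydride unmasking of a fully acylated stilbene ester (CO2Et → CH2OH, three ArO-acyl → ArOH).
2. The stilbene C–C bond comes from a late Heck coupling of a 6-bromobenzodioxane ester with 3,5-diacetoxystyrene.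
3. The 1,4-dioxane ring is the only ring built (the three arenes are bought). It is closed after both stereocentres exist and before the stilbene, by stereoretentive intramolecular Cu C(aryl)–O coupling at C–I in the presence of C–Br.
4. Key step: both stereocentres are set in one asymmetric transfer hydrogenation with dynamic kinetic resolution (ATH–DKR) of a racemic, configurationally labile α-aryloxy-β-keto ester.
5. The keto ester comes from syringic acid, ethyl malonate half-ester and 4-bromo-2-iodophenol. The halogen pattern fixes the benzodioxane regiochemistry.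

Only substrates and building blocks are numbered. Reagents are given with SMILES in the step where they are used.

## Route

**Step 1**
Reactants: 1 syringic acid
Product: 2 3,5-dimethoxy-4-(pivaloyloxy)benzoic acid
Conditions: PivCl (2.2 equiv), Et3N, DMAP (5 mol %), CH2Cl2, 0 °C→rt; then aq NaHCO3/THF, rt; H3O+
Reagents that add atoms: pivaloyl chloride, CC(C)(C)C(=O)Cl
Why: DMAP-catalysed O-acylation of the phenol, with the transient mixed anhydride hydrolysed back to the acid on work-up; the hindered, electron-withdrawing pivalate survives carbonate and amine bases later and suppresses benzylic ionisation and quinone-methide formation.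

**Step 2**
Reactants: 2; 3 potassium ethyl malonate
Product: 4 ethyl 3-[3,5-dimethoxy-4-(pivaloyloxy)phenyl]-3-oxopropanoate
Conditions: CDI, THF, rt; then 3, MgCl2, Et3N, MeCN/THF, rt→45 °C; 1 M HCl
Reagents that add atoms: potassium ethyl malonate (3), CCOC(=O)CC(=O)[O-].[K+]
Why: Masamune–Brooks homologation, in which the acyl imidazolide C-acylates the magnesium malonate enolate and CO2 is lost on acidification, under near-neutral conditions that leave the aryl pivalate intact.

**Step 3**
Reactants: 4
Product: 5 ethyl 2-bromo-3-[3,5-dimethoxy-4-(pivaloyloxy)phenyl]-3-oxopropanoate (racemic)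
Conditions: NBS (1.02 equiv), Mg(ClO4)2 (30 mol %), EtOAc, 0 °C→rt
Reagents that add atoms: N-bromosuccinimide, O=C1CCC(=O)N1Br
Why: Lewis-acid-catalysed electrophilic α-bromination of the chelated 1,3-dicarbonyl enol, which is much faster than SEAr on the acyl-deactivated ring; the new centre is racemic and does not matter.

**Step 4**
Reactants: 5; 6 4-bromo-2-iodophenol
Product: 7 ethyl 2-(4-bromo-2-iodophenoxy)-3-[3,5-dimethoxy-4-(pivaloyloxy)phenyl]-3-oxopropanoate (racemic, labile at C2)
Conditions: K2CO3 (1.5 equiv), acetone, rt
Reagents that add atoms: 4-bromo-2-iodophenol (6), Oc1ccc(Br)cc1I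
Why: Williamson-type SN2 of a phenoxide on a doubly activated bromide, the classical entry to α-aryloxy-β-keto esters; I ends up ortho and Br para to the new ether oxygen, which places the C8′–O bond para to the future vinyl group as in the target.

**Step 5 (key step)**
Reactants: 7
Product: 8 ethyl (2S,3R)-2-(4-bromo-2-iodophenoxy)-3-hydroxy-3-[3,5-dimethoxy-4-(pivaloyloxy)phenyl]propanoate (syn/threo)
Conditions: RuCl(p-cymene)[(S,S)-TsDPEN] (2 mol %), HCO2H/Et3N (5:2), CH2Cl2, 30 °C
Reagents that add atoms: none (HCO2H delivers only H)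
Why: Noyori–Ikariya ATH–DKR, established as syn-selective for α-alkoxy-β-keto esters (the α-aryloxy group is a substrate extension, not a new reaction): C2–H racemises through the enol faster than hydride transfer, the catalyst's arene CH/π contact with the aryl ketone sets C3 as R (same spatial sense as (S)-1-phenylethanol, with descriptor R because C2 outranks aryl), and only the 2S enantiomer offers the polar Felkin–Anh-matched face (C–OAr anti to hydride), so both centres are set together as syn-(2S,3R).

**Step 6**
Reactants: 8
Product: 9 ethyl (2S,3R)-6-bromo-3-[3,5-dimethoxy-4-(pivaloyloxy)phenyl]-2,3-dihydro-1,4-benzodioxine-2-carboxylate (trans)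
Conditions: CuI (10 mol %), 3,4,7,8-Me4-1,10-phenanthroline (20 mol %), Cs2CO3 (1.5 equiv), 4 Å MS, toluene (0.05 M), 80 °C
Reagents that add atoms: none
Why: Intramolecular Ullmann-type Cu-catalysed C(aryl)–O coupling that breaks only the O–H and C(aryl)–I bonds, so both stereocentres are retained and syn-8 maps onto the trans-diequatorial dioxane; six-membered closure at the ortho C–I is far faster than any reaction at the para C–Br at 80 °C, and the pivalate and ethyl ester tolerate anhydrous carbonate.

**Step 7**
Reactants: 10 3,5-dihydroxybenzaldehyde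
Product: 11 5-ethenylbenzene-1,3-diol (3,5-dihydroxystyrene), used crude
Conditions: Ph3PCH3Br (3.5 equiv), KOt-Bu (3.4 equiv), THF, 0 °C→rt; aq NH4Cl
Reagents that add atoms: methyltriphenylphosphonium bromide, C[P+](c1ccccc1)(c1ccccc1)c1ccccc1.[Br-]
Why: Wittig methylenation, in which excess base parks the phenols as phenoxides that, being meta, do not conjugatively deactivate the aldehyde.

**Step 8**
Reactants: 11
Product: 12 5-ethenyl-1,3-phenylene diacetate (3,5-diacetoxystyrene)
Conditions: Ac2O, pyridine, cat. DMAP, CH2Cl2, 0 °C→rt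
Reagents that add atoms: acetic anhydride, CC(=O)OC(C)=O
Why: Simple O-acetylation gives a storable, purifiable styrene whose protecting groups are removed in the same final hydride step.

**Step 9**
Reactants: 9; 12
Product: 13 ethyl (2S,3R)-6-[(E)-2-(3,5-diacetoxyphenyl)ethenyl]-3-[3,5-dimethoxy-4-(pivaloyloxy)phenyl]-2,3-dihydro-1,4-benzodioxine-2-carboxylate
Conditions: Pd2(dba)3 (1.5 mol %), P(t-Bu)3·HBF4 (6 mol %), Cy2NMe, dioxane, rt→50 °C (trace BHT)
Reagents that add atoms: 3,5-diacetoxystyrene (12), C=Cc1cc(OC(C)=O)cc(OC(C)=O)c1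
Why: Mizoroki–Heck reaction under bulky-trialkylphosphine conditions suited to electron-rich aryl bromides; terminal carbopalladation and syn-β-hydride elimination give the E-stilbene, and the weak hindered amine neither epimerises C2 nor cleaves the aryl esters.

**Step 10**
Reactants: 13
Product: 14 5-[(E)-2-[(2R,3R)-3-(4-hydroxy-3,5-dimethoxyphenyl)-2-(hydroxymethyl)-2,3-dihydro-1,4-benzodioxin-6-yl]ethenyl]benzene-1,3-diol
Conditions: DIBAL-H (12 equiv), THF/toluene, −78→0 °C; Rochelle salt, then cold 1 M HCl to pH 4–5
Reagents that add atoms: none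
Why: Global hydride reduction converts CO2Et to CH2OH and reductively cleaves the pivalate and both acetates in one operation, while the stilbene is inert, ester reduction outruns enolisation at low temperature, and aluminium phenoxides of p-hydroxybenzyl aryl ethers are stable at ≤0 °C; no stereocentre is touched, and C2 changes from S to R only because CH2OH ranks below C3.

## Compound list
1 | syringic acid | COc1cc(C(=O)O)cc(OC)c1O | starting material
2 | 3,5-dimethoxy-4-(pivaloyloxy)benzoic acid | COc1cc(C(=O)O)cc(OC)c1OC(=O)C(C)(C)C | intermediate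
3 | potassium ethyl malonate | CCOC(=O)CC(=O)[O-].[K+] | starting material
4 | ethyl 3-[3,5-dimethoxy-4-(pivaloyloxy)phenyl]-3-oxopropanoate | CCOC(=O)CC(=O)c1cc(OC)c(OC(=O)C(C)(C)C)c(OC)c1 | intermediate
5 | ethyl 2-bromo-3-[3,5-dimethoxy-4-(pivaloyloxy)phenyl]-3-oxopropanoate (racemic) | CCOC(=O)C(Br)C(=O)c1cc(OC)c(OC(=O)C(C)(C)C)c(OC)c1 | intermediate
6 | 4-bromo-2-iodophenol | Oc1ccc(Br)cc1I | starting material
7 | ethyl 2-(4-bromo-2-iodophenoxy)-3-[3,5-dimethoxy-4-(pivaloyloxy)phenyl]-3-oxopropanoate (racemic) | CCOC(=O)C(Oc1ccc(Br)cc1I)C(=O)c1cc(OC)c(OC(=O)C(C)(C)C)c(OC)c1 | intermediate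
8 | ethyl (2S,3R)-2-(4-bromo-2-iodophenoxy)-3-hydroxy-3-[3,5-dimethoxy-4-(pivaloyloxy)phenyl]propanoate | CCOC(=O)[C@@H](Oc1ccc(Br)cc1I)[C@H](O)c1cc(OC)c(OC(=O)C(C)(C)C)c(OC)c1 | intermediate
9 | ethyl (2S,3R)-6-bromo-3-[3,5-dimethoxy-4-(pivaloyloxy)phenyl]-2,3-dihydro-1,4-benzodioxine-2-carboxylate | CCOC(=O)[C@H]1Oc2ccc(Br)cc2O[C@@H]1c1cc(OC)c(OC(=O)C(C)(C)C)c(OC)c1 | intermediate
10 | 3,5-dihydroxybenzaldehyde | O=Cc1cc(O)cc(O)c1 | starting material
11 | 5-ethenylbenzene-1,3-diol | C=Cc1cc(O)cc(O)c1 | intermediate
12 | 5-ethenyl-1,3-phenylene diacetate | C=Cc1cc(OC(C)=O)cc(OC(C)=O)c1 | intermediate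
13 | ethyl (2S,3R)-6-[(E)-2-(3,5-diacetoxyphenyl)ethenyl]-3-[3,5-dimethoxy-4-(pivaloyloxy)phenyl]-2,3-dihydro-1,4-benzodioxine-2-carboxylate | CCOC(=O)[C@H]1Oc2ccc(/C=C/c3cc(OC(C)=O)cc(OC(C)=O)c3)cc2O[C@@H]1c1cc(OC)c(OC(=O)C(C)(C)C)c(OC)c1 | intermediate
14 | 5-[(E)-2-[(2R,3R)-3-(4-hydroxy-3,5-dimethoxyphenyl)-2-(hydroxymethyl)-2,3-dihydro-1,4-benzodioxin-6-yl]ethenyl]benzene-1,3-diol | COc1cc([C@H]2Oc3cc(/C=C/c4cc(O)cc(O)c4)ccc3O[C@@H]2CO)cc(OC)c1O | target

## Summary
**Total steps:** 10.
**Longest linear sequence:** 8 (Steps 1–6, 9, 10).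

**Three steps most likely to fail**

1. **Step 5 (ATH–DKR).** The bulky, weakly basic α-aryloxy group may erode the syn:anti ratio or slow the reduction.
   - Fallback: set both centres with an auxiliary-controlled Evans syn-glycolate aldol.
   - (S)-4-Benzyl-3-[(4-bromo-2-iodophenoxy)acetyl]oxazolidin-2-one is treated with Bu2BOTf/Et3N and 3,5-dimethoxy-4-(pivaloyloxy)benzaldehyde (from syringaldehyde). This gives the syn-(2S,3R) aldol.
   - Ethanolysis of the auxiliary rejoins the route at 8.

2. **Step 6 (Cu C–O closure on a β-hydroxy ester).** Carbonate base could trigger retro-aldol, C2 epimerisation, or E1cB opening of the product, which would threaten the ee.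
   - Fallback: remove the acidifying ester before cyclisation.
   - Reduce the activated α-aryloxy ester of 8 chemoselectively (NaBH4, THF/MeOH, pivalate retained) and silylate the primary OH with TBSCl. That OH would otherwise close a competing six-membered ring.
   - Perform the C–O coupling on the neutral substrate, then the Heck reaction, and finish with DIBAL-H plus fluoride. This adds two steps.

3. **Step 4 (SN2 on the α-bromo-β-keto ester).** The hindered, weakly nucleophilic phenoxide may instead deprotonate 5 or cause bromine transfer and disproportionation.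
   - Fallback: switch to carbenoid chemistry.
   - Carry out Regitz diazo transfer on 4 (p-ABSA, Et3N), then Rh2(OAc)4-catalysed O–H insertion into phenol 6 under neutral conditions.
   - This gives 7 in the same number of steps and also removes any risk of ring bromination in Step 3.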